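The target in the four earlier runs stops rising within hours, near 10.1 % of the substrate charged in the north-west run and near 15.2 % in the south-west run, so the next run has to choose how the charges go in.

| flask | substrate | partner | protic impurity | remark | time |
|---|---|---|---|---|---|
| north-west | 0.22 M | 0.33 M | 0.22 M | run made earlier |  |
| west | 0.31 M | 0.33 M | 0.22 M | run made earlier |  |
| south | 0.48 M | 0.33 M | 0.22 M | run made earlier |  |
| south-west | 0.22 M | 0.49 M | 0.22 M | run made earlier |  |
| Wednesday's | 0.22 M (in portions, 2, over 8.0 h) | 0.330 M | 0.220 M | first portion at the start, last at 8.0 h | 20 h |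
| Friday's | 0.22 M (fed, over 8.0 h) | 0.330 M | 0.220 M | all else is in the flask from the start; the feed brings no volume worth counting | 20 h |
| Monday's | 0.22 M | 0.330 M (fed, over 8.0 h) | 0.220 M | all else is in the flask from the start; the feed brings no volume worth counting | 20 h |
| Saturday's | 0.22 M | 0.330 M | 0.220 M | everything together at the start | 20 h |

- north-west (time / h: target / %, substrate / %): 1.50: 8.3, 28.5; 4.00: 10.1, 25.2; 8.00: 9.9, 26.0; 20.0: 10.9, 25.8
- west (time / h: target / %, substrate / %): 1.50: 7.0, 28.4; 4.00: 9.8, 25.9; 8.00: 10.0, 26.0; 12.0: 9.9, 26.1
- south (time / h: target / %, substrate / %): 1.00: 4.8, 32.3; 2.00: 8.8, 26.5; 5.00: 9.9, 26.4; 12.0: 8.9, 26.1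
- south-west (time / h: target / %, substrate / %): 1.00: 7.7, 30.6; 2.00: 12.7, 25.3; 5.00: 15.2, 24.4; 12.0: 14.4, 24.9

(readings scatter by 0.5 percentage points)



* the best flask by amount of target, in percent of the substrate charged; "all alike" if 1.5 percentage points covers them all (Wednesday's / Friday's / Monday's / Saturday's / all alike)
* amount of target at the end, in percent of the substrate charged, Wednesday's
* amount of target at the end, in percent of the substrate charged, Friday's
* amount of target at the end, in percent of the substrate charged, Monday's
* amount of target at the end, in percent of the substrate charged, Saturday's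

The substrate charge leaves the north-west percentage where it is (10.1 %, 10.0 %, 9.9 % from 0.22 M to 0.48 M), but partner raised by a factor of 1.48 raises it by a factor of 1.50. The stall is therefore read here as partner being spent. The north-west run gives 0.306 M⁻¹ as the capture, the share of the charged substrate that becomes target per molar of partner spent with the whole substrate present. The south-west run reads 0.310 M⁻¹.

The south-west target stands at 7.7 % after 1.00 h, half of its plateau, so partner is taken to be spent at a mean time of 1.44 h. Saturday's then gives 10.1 %, and Monday's, whose partner enters over the whole substrate, gives the same figure. In Wednesday's that mean time is shorter than the wait for the last portion, so partner meets half of the substrate, which gives 5.05 %. In Friday's the feed has brought in 18.0 % of the substrate by that time, which gives 1.82 %. The next run therefore keeps the substrate whole at the start and does not feed it.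

The forecast gives 10.1 %, 10.1 %, 10.1 % and 10.1 % for Wednesday's, Friday's, Monday's and Saturday's, and so all alike, on the ground that “Every flask therefore reaches the same equilibrium”.

The flasks give 5.40 % for Wednesday's, 1.31 % for Friday's, 12.3 % for Monday's and 10.4 % for Saturday's, so the best is Monday's.

    substrate ⇌ open intermediate (K = 2.50, k = 2.00 h⁻¹)
    partner → second intermediate (k = 2.40 h⁻¹)
    open intermediate + second intermediate → target (k = 0.940 M⁻¹ h⁻¹)
    partner + protic impurity → quenched reagent (k = 0.280 M⁻¹ h⁻¹)
    second intermediate → side product (k = 1.50 h⁻¹)

Saturday's stands at 10.4 % against the reckoned 10.1 %, but Monday's lies 1.9 percentage points above Saturday's, where the reckoning had a tie. Monday's own capture is 0.371 M⁻¹, larger than the reading. On a neighbour of Monday's with 0.083 M of partner it gives 3.08 %, and that neighbour stands at 3.22 %. Monday's has come to rest: at 20.0 h partner, the limiting reagent, is at 0 % of its charge, while open intermediate stands at 62.7 %. After 200 h Monday's target still reads 12.3 %, and Friday's reads 1.31 %.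

The runs are simulated on assumed constants; the scatter is artificial.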